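**Retrosynthetic overview**
- C8–OOH is made last, by a cobalt-hydride 1,2-hydroperoxidation of a macrocyclic 6E,8(19)-diene (new C–O bond-forming step).
- The δ-lactone (C3–O) comes from stereoinvertive 6-exo opening of the 3,4-epoxide by the C16 carboxylate; C15 is set by equilibration; the acid comes from the isopropenyl group.
- The 14-membered ring is closed by diene–ene ring-closing metathesis (C6=C7); C9–C10 and C5–C6 come from isoprenyl and vinyl Grignard substitution of a bis(epoxy triflate).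
- Both oxiranes (C3/C4, C11/C12) come from one double Sharpless epoxidation; the two E-alkenes from Wittig and Horner–Wadsworth–Emmons olefination of a keto aldehyde.
- C1 and ten carbons come from (R)-limonene oxide by periodate cleavage. Ring order: two oxiranes, then the 14-membered carbocycle, then the δ-lactone.

Assumption: cembrane numbering is used for macrocycles and locants (ring C1–C14; C1 bears C15, which carries C16 and methyl C17; methyls C18, C19, C20 sit on C4, C8, C12).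
Assumption: isoprenylmagnesium chloride, CH2=CH–C(=CH2)–CH2MgCl, is made beforehand from isoprene and used as a reagent; commercial (+)-limonene 1,2-oxide is the cis/trans mixture.

**Step 1**
Reactants: 1 (4R)-limonene 1,2-oxide (cis/trans mixture)
Product: 3 (3R)-6-oxo-3-(prop-1-en-2-yl)heptanal, via p-menth-8-ene-1,2-diol 2 (not isolated)
Conditions: H5IO6 (1.2 equiv), THF/H2O, 0 °C to rt
Reagents that add atoms: water, O
Why: Periodic acid hydrolyses the epoxide and cleaves the resulting 1,2-diol (Malaprade glycol cleavage) in one pot; the stereocentre (future C1) and the isopropenyl group are untouched.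

**Step 2**
Reactants: 3 (3R)-6-oxo-3-(prop-1-en-2-yl)heptanal
Product: 4 ethyl (2E,5R)-2-methyl-8-oxo-5-(prop-1-en-2-yl)non-2-enoate
Conditions: Ph3P=C(CH3)CO2Et (1.2 equiv), CH2Cl2, rt
Reagents that add atoms: ethyl 2-(triphenylphosphoranylidene)propanoate, CCOC(=O)C(C)=P(c1ccccc1)(c1ccccc1)c1ccccc1
Why: The stabilised Wittig ylide reacts only with the aldehyde (not the methyl ketone) and gives the E-trisubstituted enoate (E:Z above 95:5), fixing the C3=C4 geometry.

**Step 3**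
Reactants: 4 ethyl (2E,5R)-2-methyl-8-oxo-5-(prop-1-en-2-yl)non-2-enoate
Product: 5 diethyl (2E,5R,8E)-2,8-dimethyl-5-(prop-1-en-2-yl)deca-2,8-dienedioate
Conditions: (EtO)2P(O)CH2CO2Et, NaH, THF, 0 to 50 °C; 8Z isomer removed on silica
Reagents that add atoms: triethyl phosphonoacetate, CCOC(=O)CP(=O)(OCC)OCC
Why: Horner–Wadsworth–Emmons olefination of the methyl ketone gives the E-β-methyl enoate as the major isomer (about 4:1), fixing the C11=C12 geometry.

**Step 4**
Reactants: 5 diethyl (2E,5R,8E)-2,8-dimethyl-5-(prop-1-en-2-yl)deca-2,8-dienedioate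
Product: 6 (2E,5R,8E)-2,8-dimethyl-5-(prop-1-en-2-yl)deca-2,8-diene-1,10-diol
Conditions: i-Bu2AlH (5 equiv), CH2Cl2, −78 to 0 °C; Rochelle salt work-up
Reagents that add atoms: none
Why: Hydride 1,2-reduction of both enoates gives the two primary allylic alcohols without touching any alkene.

**Step 5**
Reactants: 6 (2E,5R,8E)-2,8-dimethyl-5-(prop-1-en-2-yl)deca-2,8-diene-1,10-diol
Product: 7 {(2S,3S)-3-[(2R)-4-[(2S,3S)-3-(hydroxymethyl)-2-methyloxiran-2-yl]-2-(prop-1-en-2-yl)butyl]-2-methyloxiran-2-yl}methanol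
Conditions: Ti(Oi-Pr)4 (20 mol%), L-(+)-diethyl tartrate (24 mol%), t-BuOOH (4 equiv), 4 Å sieves, CH2Cl2, −20 °C
Reagents that add atoms: tert-butyl hydroperoxide, CC(C)(C)OO
Why: Double Sharpless asymmetric epoxidation under reagent control (same facial sense as geraniol giving the 2S,3S epoxide with L-(+)-tartrate) sets C3, C4, C11 and C12 as S; the isopropenyl group has no allylic hydroxyl and is not epoxidised.

**Step 6**
Reactants: 7 {(2S,3S)-3-[(2R)-4-[(2S,3S)-3-(hydroxymethyl)-2-methyloxiran-2-yl]-2-(prop-1-en-2-yl)butyl]-2-methyloxiran-2-yl}methanol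
Product: 10 (2S,3S)-2-methyl-3-[(2R)-2-(prop-1-en-2-yl)-4-{(2S,3S)-2-methyl-3-(3-methylidenepent-4-en-1-yl)oxiran-2-yl}butyl]-2-(prop-2-en-1-yl)oxirane, via bis-triflate 8 (not isolated), via C10-isoprenyl mono-triflate 9 (not isolated)
Conditions: n-BuLi (2.0 equiv), Et2O, −78 °C; Tf2O (2.05 equiv); CH2=CH–C(=CH2)–CH2MgCl (1.05 equiv), CuI (5 mol%), −78 °C; then CH2=CHMgBr (4 equiv), CuI (15 mol%), −78 to −20 °C
Reagents that add atoms: trifluoromethanesulfonic anhydride (stays only in 8 and 9), O=S(=O)(OS(=O)(=O)C(F)(F)F)C(F)(F)F; (2-methylidenebut-3-en-1-yl)magnesium chloride, C=CC(=C)C[Mg]Cl; vinylmagnesium bromide, C=C[Mg]Br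
Why: Two copper-catalysed Grignard SN2 displacements of primary triflates: the C10 triflate (β-carbon a CH) takes the limiting isoprenyl reagent much faster than the neopentyl-like C5 triflate (β-carbon quaternary), which then takes excess vinyl reagent; the isoprenyl reagent is a symmetrical allyl system, so no regioisomers arise and no stereocentre is touched.

**Step 7**
Reactants: 10 (2S,3S)-2-methyl-3-[(2R)-2-(prop-1-en-2-yl)-4-{(2S,3S)-2-methyl-3-(3-methylidenepent-4-en-1-yl)oxiran-2-yl}butyl]-2-(prop-2-en-1-yl)oxirane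
Product: 11 (1R,3S,4S,6E,11S,12S)-3,4:11,12-diepoxycembra-6,8(19),15-triene
Conditions: second-generation Grubbs catalyst RuCl2(=CHPh)(PCy3)(H2IMes) (10 mol%), CH2Cl2 (1 mM), 40 °C
Reagents that add atoms: none
Why: Diene–ene ring-closing metathesis between the two monosubstituted alkene termini closes the 14-membered ring; the hindered 1,1-disubstituted alkenes are spectators and the conjugated 6E diene is the expected major isomer.

**Step 8**
Reactants: 11 (1R,3S,4S,6E,11S,12S)-3,4:11,12-diepoxycembra-6,8(19),15-triene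
Product: 13 (1R,3S,4S,6E,11S,12S,15RS)-3,4:11,12-diepoxycembra-6,8(19)-dien-16-ol, via B-alkyl-9-BBN adduct 12 (not isolated)
Conditions: 9-BBN (1.2 equiv), THF, 0 °C to rt; then NaOH, H2O2, 0 °C
Reagents that add atoms: 9-borabicyclo[3.3.1]nonane (boron stays only in 12), B1C2CCCC1CCC2; hydrogen peroxide, OO
Why: Hydroboration–oxidation: 9-BBN adds anti-Markovnikov to the isolated isopropenyl alkene much faster than to the conjugated diene; C15 forms as an epimer mixture that is corrected in step 10.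

**Step 9**
Reactants: 13 (1R,3S,4S,6E,11S,12S,15RS)-3,4:11,12-diepoxycembra-6,8(19)-dien-16-ol
Product: 15 (1R,3S,4S,6E,11S,12S,15RS)-3,4:11,12-diepoxycembra-6,8(19)-dien-16-oic acid, via C16 aldehyde 14 (not isolated)
Conditions: TEMPO (20 mol%), PhI(OAc)2 (2.5 equiv), MeCN/pH 7 phosphate buffer, 0 °C to rt
Reagents that add atoms: water, O
Why: Oxoammonium (TEMPO) oxidation takes the primary alcohol through the aldehyde hydrate to the acid under buffered, metal-free conditions that spare the epoxides and the diene.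

**Step 10**
Reactants: 15 (1R,3S,4S,6E,11S,12S,15RS)-3,4:11,12-diepoxycembra-6,8(19)-dien-16-oic acid
Product: 17 (1R,3R,4S,6E,11S,12S,15S)-11,12-epoxy-4-hydroxycembra-6,8(19)-dien-16,3-olide, via C15-epimeric lactones 16 (not isolated)
Conditions: DBU (0.3 equiv), MeCN, 60 °C
Reagents that add atoms: none
Why: The amidinium carboxylate opens the 3,4-epoxide by intramolecular SN2 attack at secondary C3 (6-exo-tet), inverting C3 to R and leaving the C4 tertiary alcohol with retention; DBU then equilibrates the lactone α-carbon to the all-equatorial 15S epimer.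

**Step 11**
Reactants: 17 (1R,3R,4S,6E,11S,12S,15S)-11,12-epoxy-4-hydroxycembra-6,8(19)-dien-16,3-olide
Product: 19 (1R,3R,4S,6E,8S,11S,12S,15S)-11,12-epoxy-8-hydroperoxy-4-hydroxycembr-6-en-16,3-olide, via triethylsilyl peroxide 18 (not isolated)
Conditions: [trans-N,N′-bis(3,5-di-tert-butylsalicylidene)cyclohexane-1,2-diaminato]cobalt, C36H52CoN2O2 (5 mol%; whichever enantiomer gives the 8S configuration), O2 (1 atm), Et3SiH (3 equiv), ClCH2CH2Cl, rt; then Bu4NF, AcOH, THF, 0 °C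
Reagents that add atoms: dioxygen, O=O; triethylsilane (silicon stays only in 18), CC[SiH](CC)CC
Why: Proposed new method: cobalt-hydride hydrogen-atom transfer to the exocyclic CH2 (C19) of the 2-alkyl-1,3-diene gives the C6–C7–C8 allyl radical, which divalent cobalt captures as the σ-allyl complex at the less hindered C6; O2 then inserts with allylic transposition (SH2′, as known for allylcobalt complexes), so the O–O bond forms at tertiary C8 on the face chosen by the C2-symmetric salen ligand while the 6E alkene is restored, and Et3SiH releases the silyl peroxide and regenerates the hydride; the closest known reaction type is the Mukaiyama–Isayama hydroperoxysilylation of isolated alkenes, not yet shown as a regio- and face-selective 1,2-addition to a 2-alkyl-1,3-diene.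

**Compound list**
1 | (4R)-limonene 1,2-oxide, (4R)-1-methyl-4-(prop-1-en-2-yl)-7-oxabicyclo[4.1.0]heptane, cis/trans mixture | CC12OC1C[C@@H](CC2)C(C)=C | starting material
2 | (4R)-p-menth-8-ene-1,2-diol (not isolated) | CC1(O)C(O)C[C@@H](CC1)C(C)=C | intermediate
3 | (3R)-6-oxo-3-(prop-1-en-2-yl)heptanal | CC(=O)CC[C@H](CC=O)C(C)=C | intermediate
4 | ethyl (2E,5R)-2-methyl-8-oxo-5-(prop-1-en-2-yl)non-2-enoate | CC(=O)CC[C@H](C/C=C(\C)C(=O)OCC)C(C)=C | intermediate
5 | diethyl (2E,5R,8E)-2,8-dimethyl-5-(prop-1-en-2-yl)deca-2,8-dienedioate | CCOC(=O)/C=C(\C)CC[C@H](C/C=C(\C)C(=O)OCC)C(C)=C | intermediate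
6 | (2E,5R,8E)-2,8-dimethyl-5-(prop-1-en-2-yl)deca-2,8-diene-1,10-diol | OC/C=C(\C)CC[C@H](C/C=C(\C)CO)C(C)=C | intermediate
7 | {(2S,3S)-3-[(2R)-4-[(2S,3S)-3-(hydroxymethyl)-2-methyloxiran-2-yl]-2-(prop-1-en-2-yl)butyl]-2-methyloxiran-2-yl}methanol | OC[C@@H]1O[C@@]1(C)CC[C@H](C[C@@H]1O[C@@]1(C)CO)C(C)=C | intermediate
8 | bis(trifluoromethanesulfonate) of 7 (both CH2OH as CH2OTf; not isolated) | FC(F)(F)S(=O)(=O)OC[C@@H]1O[C@@]1(C)CC[C@H](C[C@@H]1O[C@@]1(C)COS(=O)(=O)C(F)(F)F)C(C)=C | intermediate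
9 | {(2S,3S)-2-methyl-3-[(2R)-4-{(2S,3S)-2-methyl-3-(3-methylidenepent-4-en-1-yl)oxiran-2-yl}-2-(prop-1-en-2-yl)butyl]oxiran-2-yl}methyl trifluoromethanesulfonate (not isolated) | C=CC(=C)CC[C@@H]1O[C@@]1(C)CC[C@H](C[C@@H]1O[C@@]1(C)COS(=O)(=O)C(F)(F)F)C(C)=C | intermediate
10 | (2S,3S)-2-methyl-3-[(2R)-2-(prop-1-en-2-yl)-4-{(2S,3S)-2-methyl-3-(3-methylidenepent-4-en-1-yl)oxiran-2-yl}butyl]-2-(prop-2-en-1-yl)oxirane | C=CC(=C)CC[C@@H]1O[C@@]1(C)CC[C@H](C[C@@H]1O[C@@]1(C)CC=C)C(C)=C | intermediate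
11 | (1R,3S,4S,6E,11S,12S)-3,4:11,12-diepoxycembra-6,8(19),15-triene | C=C1/C=C/C[C@]2(C)O[C@H]2C[C@@H](CC[C@]2(C)O[C@H]2CC1)C(C)=C | intermediate
12 | B-[(1R,3S,4S,6E,11S,12S,15RS)-3,4:11,12-diepoxycembra-6,8(19)-dien-16-yl]-9-borabicyclo[3.3.1]nonane (not isolated) | C=C1/C=C/C[C@]2(C)O[C@H]2C[C@@H](CC[C@]2(C)O[C@H]2CC1)C(C)CB1C2CCCC1CCC2 | intermediate
13 | (1R,3S,4S,6E,11S,12S,15RS)-3,4:11,12-diepoxycembra-6,8(19)-dien-16-ol | C=C1/C=C/C[C@]2(C)O[C@H]2C[C@@H](CC[C@]2(C)O[C@H]2CC1)C(C)CO | intermediate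
14 | (1R,3S,4S,6E,11S,12S,15RS)-3,4:11,12-diepoxycembra-6,8(19)-dien-16-al (not isolated) | C=C1/C=C/C[C@]2(C)O[C@H]2C[C@@H](CC[C@]2(C)O[C@H]2CC1)C(C)C=O | intermediate
15 | (1R,3S,4S,6E,11S,12S,15RS)-3,4:11,12-diepoxycembra-6,8(19)-dien-16-oic acid | C=C1/C=C/C[C@]2(C)O[C@H]2C[C@@H](CC[C@]2(C)O[C@H]2CC1)C(C)C(=O)O | intermediate
16 | (1R,3R,4S,6E,11S,12S,15RS)-11,12-epoxy-4-hydroxycembra-6,8(19)-dien-16,3-olide (not isolated) | CC1C(=O)O[C@@H]2C[C@H]1CC[C@]1(C)O[C@H]1CCC(=C)/C=C/C[C@]2(C)O | intermediate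
17 | (1R,3R,4S,6E,11S,12S,15S)-11,12-epoxy-4-hydroxycembra-6,8(19)-dien-16,3-olide | C[C@@H]1C(=O)O[C@@H]2C[C@H]1CC[C@]1(C)O[C@H]1CCC(=C)/C=C/C[C@]2(C)O | intermediate
18 | (1R,3R,4S,6E,8S,11S,12S,15S)-11,12-epoxy-4-hydroxy-8-(triethylsilylperoxy)cembr-6-en-16,3-olide (not isolated) | C[C@@H]1C(=O)O[C@@H]2C[C@H]1CC[C@]1(C)O[C@H]1CC[C@](C)(OO[Si](CC)(CC)CC)/C=C/C[C@]2(C)O | intermediate
19 | (1R,3R,4S,6E,8S,11S,12S,15S)-11,12-epoxy-8-hydroperoxy-4-hydroxycembr-6-en-16,3-olide | C[C@@H]1C(=O)O[C@@H]2C[C@H]1CC[C@]1(C)O[C@H]1CC[C@](C)(OO)/C=C/C[C@]2(C)O | target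

**Step count and risks**
Total steps: 11. Longest linear sequence: 11 steps (1 to 19, fully linear).

Steps most likely to fail:

Step 11 (the new reaction). Oxygen capture at C6 instead of C8, or the wrong C8 face, cannot be excluded, and the matching ligand enantiomer must be found by trial. The fallback uses known chemistry and runs from 17 back to 19. Chromium-tricarbonyl-catalysed 1,4-hydrogenation of the s-cis diene [(η6-C10H8)Cr(CO)3, H2 50 atm, acetone, 40 °C] adds hydrogen to C6 and C19 and can only give the 7E trisubstituted alkene, (1R,3R,4S,7E,11S,12S,15S)-11,12-epoxy-4-hydroxycembr-7-en-16,3-olide F1. A Schenck ene reaction of F1 (O2, hν, tetraphenylporphyrin, CH2Cl2, 0 °C) then gives 19, which is separated from the 7-hydroperoxy-8(19)-ene regioisomer and any C8 epimer.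

Step 7 (macrocyclic diene–ene metathesis). Oligomerisation, attack at the 1,1-disubstituted diene terminus or poor 6E selectivity are possible. The fallback runs from bis-triflate 8 (made as in step 6) back to 11. Me3SiC≡CCH2Li (1.05 equiv, −78 °C) replaces the isoprenyl reagent and gives the C10-(4-trimethylsilylbut-3-ynyl) mono-triflate F2; CH2=CHMgBr/CuI then gives the silylated enyne F3; K2CO3 in MeOH gives the terminal alkyne F4. Ring-closing enyne metathesis in the endo mode (second-generation Grubbs catalyst, ethene atmosphere, CH2Cl2, 40 °C) converts F4 directly into 11, the alkene CH2 becoming the C19 exo-methylene.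

Step 6 (site-selective double substitution). The neopentyl-like C5 triflate may resist the vinyl copper reagent or decompose first. The fallback runs from mono-triflate 9 (in the flask) back to 10. LiC≡CSiMe3 (−78 to −20 °C), a much better nucleophile for hindered triflates, gives the C5-propargylic silylalkyne F5; K2CO3 in MeOH gives the terminal alkyne F6; semi-hydrogenation (H2, Pd on CaCO3 poisoned with Pb(OAc)2, quinoline) gives the vinyl compound 10.

**Further compounds**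
F1 | step 11 | (1R,3R,4S,7E,11S,12S,15S)-11,12-epoxy-4-hydroxycembr-7-en-16,3-olide | C[C@@H]1C(=O)O[C@@H]2C[C@H]1CC[C@]1(C)O[C@H]1CC/C(C)=C/CC[C@]2(C)O
F2 | step 7 | {(2S,3S)-2-methyl-3-[(2R)-4-{(2S,3S)-2-methyl-3-[4-(trimethylsilyl)but-3-yn-1-yl]oxiran-2-yl}-2-(prop-1-en-2-yl)butyl]oxiran-2-yl}methyl trifluoromethanesulfonate | C[Si](C)(C)C#CCC[C@@H]1O[C@@]1(C)CC[C@H](C[C@@H]1O[C@@]1(C)COS(=O)(=O)C(F)(F)F)C(C)=C
F3 | step 7 | (2S,3S)-2-methyl-3-[(2R)-4-{(2S,3S)-2-methyl-3-[4-(trimethylsilyl)but-3-yn-1-yl]oxiran-2-yl}-2-(prop-1-en-2-yl)butyl]-2-(prop-2-en-1-yl)oxirane | C[Si](C)(C)C#CCC[C@@H]1O[C@@]1(C)CC[C@H](C[C@@H]1O[C@@]1(C)CC=C)C(C)=C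
F4 | step 7 | (2S,3S)-3-[(2R)-4-[(2S,3S)-3-(but-3-yn-1-yl)-2-methyloxiran-2-yl]-2-(prop-1-en-2-yl)butyl]-2-methyl-2-(prop-2-en-1-yl)oxirane | C#CCC[C@@H]1O[C@@]1(C)CC[C@H](C[C@@H]1O[C@@]1(C)CC=C)C(C)=C
F5 | step 6 | (2S,3S)-2-methyl-3-[(2R)-4-{(2S,3S)-2-methyl-3-(3-methylidenepent-4-en-1-yl)oxiran-2-yl}-2-(prop-1-en-2-yl)butyl]-2-[3-(trimethylsilyl)prop-2-yn-1-yl]oxirane | C=CC(=C)CC[C@@H]1O[C@@]1(C)CC[C@H](C[C@@H]1O[C@@]1(C)CC#C[Si](C)(C)C)C(C)=C
F6 | step 6 | (2S,3S)-2-methyl-3-[(2R)-4-{(2S,3S)-2-methyl-3-(3-methylidenepent-4-en-1-yl)oxiran-2-yl}-2-(prop-1-en-2-yl)butyl]-2-(prop-2-yn-1-yl)oxirane | C=CC(=C)CC[C@@H]1O[C@@]1(C)CC[C@H](C[C@@H]1O[C@@]1(C)CC#C)C(C)=C
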